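**Retrosynthetic overview**

1. The target is epicatechin gallate-(4β→8)-epicatechin gallate-(4β→6)-catechin. No ring is built: rings A, B and C of each flavan unit come intact from (−)-epicatechin and (+)-catechin, and both galloyl rings from 3,4,5-tris(benzyloxy)benzoic acid.
2. The biomimetic events are the two interflavan C–C bonds, each made as in proanthocyanidin chain extension: a C4 flavanyl cation is captured by a phloroglucinol-type ring A.
3. Last bond: C4(middle)–C6(bottom), by a convergent [2+1] union of a dimeric C4 cation, generated directly from C4–H by hydride abstraction, with an 8-bromo-blocked catechin.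
4. First bond: C4(top)–C8(middle), from an 8-bromo-capped epicatechin gallate C4 cation and a second molecule of the same perbenzylated epicatechin gallate. Each 3-O-galloyl group steers attack to the β face.
5. Eighteen benzyl ethers and the two C8 bromides (cap and block) are removed in one final hydrogenolysis.

Assumption: the SMILES is read as (−)-epicatechin 3-O-gallate-(4β→8)-(−)-epicatechin 3-O-gallate-(4β→6)-(+)-catechin (top 2R,3R,4R; middle 2R,3R,4S; bottom 2R,3S). (−)-Epicatechin, (+)-catechin and 3,4,5-tris(benzyloxy)benzoic acid are taken as commercial materials; "ECG" below means the epicatechin 3-O-gallate skeleton.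

**Route**

Step 1
Reactants: 1 (−)-epicatechin
Product: 2 5,7,3',4'-tetra-O-benzyl-(−)-epicatechin (3-OH free; 2R,3R unchanged)
Conditions: BnBr (4.4 equiv), K2CO3 (6 equiv), DMF, 0 °C to rt, 12 h, Ar
Reagents that add atoms: benzyl bromide, BrCc1ccccc1
Why: Williamson ether synthesis that is chemoselective for the four phenols because K2CO3 does not deprotonate the secondary C3 alcohol, the low temperature suppressing C-benzylation of ring A and C2 epimerisation.

Step 2
Reactants: 2 5,7,3',4'-tetra-O-benzyl-(−)-epicatechin; 3 3,4,5-tris(benzyloxy)benzoic acid (1.3 equiv)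
Product: 4 hepta-O-benzyl-ECG (3-O-(3,4,5-tribenzyloxybenzoyl) ester of 2; 2R,3R)
Conditions: DCC (1.5 equiv), DMAP (0.2 equiv), CH2Cl2, 0 °C to rt, 16 h
Reagents that add atoms: none
Why: Steglich esterification in which DCC activates acid 3 as the O-acylisourea and DMAP relays the acyl group to the hindered axial C3 alcohol, with retention at C3 because the C3–O bond is never broken.

Step 3
Reactants: 4 hepta-O-benzyl-ECG
Product: 5 8-bromo-hepta-O-benzyl-ECG (C8 cap)
Conditions: NBS (1.0 equiv), CH2Cl2, −78 °C to 0 °C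
Reagents that add atoms: N-bromosuccinimide, O=C1CCC(=O)N1Br
Why: Electrophilic aromatic bromination of the most electron-rich ring (ring A) at C8, which is flanked by one benzyloxy group and the tied-back ring oxygen and so reacts well ahead of the doubly flanked C6, giving the cap that later prevents self-condensation.

Step 4
Reactants: 5 8-bromo-hepta-O-benzyl-ECG (cation precursor); 4 hepta-O-benzyl-ECG (C8 nucleophile)
Product: 7 8-bromo-hepta-O-benzyl-ECG-(4β→8)-hepta-O-benzyl-ECG (protected top–middle dimer), via benzylic cation ion pair 6 (not isolated)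
Conditions: DDQ (1.0 equiv), 4 Å MS, CH2Cl2, 0 °C to rt, 2 h; then 4 (1.5 equiv), BF3·OEt2 (0.3 equiv), −78 to −30 °C
Reagents that add atoms: none
Why: Proposed new method: DDQ abstracts the C4 hydride of 5 (benzylic, ortho/para to the ring A ether oxygens) to give the C4 cation of biosynthetic chain extension, which without an alcohol trap is held as the α-face galloyl-bridged dioxolanylium/DDQH adduct 6 (5 cannot self-condense because C8 is brominated), and BF3·OEt2 then lets the more accessible C8 of 4 attack in a Friedel–Crafts alkylation from the β face, anti to the participating 3-O-galloyl group, setting the new C4 centre as 4β (3,4-trans); the closest known chemistry is DDQ-mediated cross-dehydrogenative coupling of benzylic ethers with arenes and the two-step DDQ/alcohol then Lewis-acid interflavan coupling.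

Step 5
Reactants: 8 (+)-catechin
Product: 9 5,7,3',4'-tetra-O-benzyl-(+)-catechin (3-OH free)
Conditions: BnBr (4.4 equiv), K2CO3 (6 equiv), DMF, 0 °C to rt, 12 h, Ar
Reagents that add atoms: benzyl bromide, BrCc1ccccc1
Why: Williamson ether synthesis that is chemoselective for the four phenols because K2CO3 does not deprotonate the secondary C3 alcohol, with no change at C2 or C3.

Step 6
Reactants: 9 5,7,3',4'-tetra-O-benzyl-(+)-catechin
Product: 10 8-bromo-5,7,3',4'-tetra-O-benzyl-(+)-catechin (C8 block)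
Conditions: NBS (1.0 equiv), CH2Cl2, −78 °C to rt
Reagents that add atoms: N-bromosuccinimide, O=C1CCC(=O)N1Br
Why: Electrophilic aromatic bromination that goes selectively to C8 of ring A for the same steric reason as in step 3, leaving C6 as the only nucleophilic position for the later 4→6 bond.

Step 7
Reactants: 7 protected top–middle dimer (cation precursor); 10 8-bromo-5,7,3',4'-tetra-O-benzyl-(+)-catechin (C6 nucleophile)
Product: 12 8-bromo-hepta-O-benzyl-ECG-(4β→8)-hepta-O-benzyl-ECG-(4β→6)-8-bromo-tetra-O-benzyl-catechin (protected trimer), via dimer benzylic cation ion pair 11 (not isolated)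
Conditions: DDQ (1.0 equiv), 4 Å MS, CH2Cl2, 0 °C to rt, 3 h; then 10 (3 equiv), BF3·OEt2 (0.5 equiv), −78 to −20 °C
Reagents that add atoms: none
Why: Proposed new method: the oxidative activation of step 4 applied to the dimer, where only the C4 methylene of the lower unit has a C–H bond able to overlap with an electron-rich ring A (the upper C4–H is a crowded, in-plane diarylmethine), so hydride abstraction gives cation 11, which has no free C8 and is captured in a Friedel–Crafts alkylation by the excess of 10 at its only open position, C6, again anti to the bridging 3-O-galloyl group so that the new centre is 4β; the closest known chemistry is DDQ cross-dehydrogenative coupling and halogen-capped Lewis-acid 4→6 interflavan coupling.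

Step 8
Reactants: 12 protected trimer
Product: 13 target CNP0154615.1
Conditions: H2 (1 atm), Pd(OH)2/C (20 wt%), NaOAc (2.2 equiv), THF/MeOH/H2O 20:1:1, rt, 12 h; filtration under Ar, Sephadex LH-20
Reagents that add atoms: none
Why: Heterogeneous catalytic hydrogenolysis that cleaves all eighteen benzyl ethers and both aryl C–Br bonds in one operation (NaOAc buffers the HBr), while the gallate esters, the interflavan bonds and all eight stereocentres are inert.

**Compound list**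

1 | (−)-epicatechin, (2R,3R) | O[C@@H]1Cc2c(O)cc(O)cc2O[C@@H]1c1ccc(O)c(O)c1 | starting material
2 | 5,7,3',4'-tetra-O-benzyl-(−)-epicatechin | O[C@@H]1Cc2c(OCc3ccccc3)cc(OCc3ccccc3)cc2O[C@@H]1c1ccc(OCc2ccccc2)c(OCc2ccccc2)c1 | intermediate
3 | 3,4,5-tris(benzyloxy)benzoic acid | OC(=O)c1cc(OCc2ccccc2)c(OCc2ccccc2)c(OCc2ccccc2)c1 | starting material
4 | hepta-O-benzyl-ECG | O=C(O[C@@H]1Cc2c(OCc3ccccc3)cc(OCc3ccccc3)cc2O[C@@H]1c1ccc(OCc2ccccc2)c(OCc2ccccc2)c1)c1cc(OCc2ccccc2)c(OCc2ccccc2)c(OCc2ccccc2)c1 | intermediate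
5 | 8-bromo-hepta-O-benzyl-ECG | O=C(O[C@@H]1Cc2c(OCc3ccccc3)cc(OCc3ccccc3)c(Br)c2O[C@@H]1c1ccc(OCc2ccccc2)c(OCc2ccccc2)c1)c1cc(OCc2ccccc2)c(OCc2ccccc2)c(OCc2ccccc2)c1 | intermediate
6 | C4 cation of 5 (galloyl-bridged on the α face) as ion pair with the DDQ-derived hydroquinone monoanion | O=C(O[C@@H]1[CH+]c2c(OCc3ccccc3)cc(OCc3ccccc3)c(Br)c2O[C@@H]1c1ccc(OCc2ccccc2)c(OCc2ccccc2)c1)c1cc(OCc2ccccc2)c(OCc2ccccc2)c(OCc2ccccc2)c1.[O-]c1c(Cl)c(Cl)c(O)c(C#N)c1C#N | intermediate
7 | 8-bromo-hepta-O-benzyl-ECG-(4β→8)-hepta-O-benzyl-ECG | O=C(O[C@@H]1[C@@H](c2c(OCc4ccccc4)cc(OCc4ccccc4)c3c2O[C@H](c2ccc(OCc4ccccc4)c(OCc4ccccc4)c2)[C@H](OC(=O)c2cc(OCc4ccccc4)c(OCc4ccccc4)c(OCc4ccccc4)c2)C3)c2c(OCc3ccccc3)cc(OCc3ccccc3)c(Br)c2O[C@@H]1c1ccc(OCc2ccccc2)c(OCc2ccccc2)c1)c1cc(OCc2ccccc2)c(OCc2ccccc2)c(OCc2ccccc2)c1 | intermediate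
8 | (+)-catechin, (2R,3S) | O[C@H]1Cc2c(O)cc(O)cc2O[C@@H]1c1ccc(O)c(O)c1 | starting material
9 | 5,7,3',4'-tetra-O-benzyl-(+)-catechin | O[C@H]1Cc2c(OCc3ccccc3)cc(OCc3ccccc3)cc2O[C@@H]1c1ccc(OCc2ccccc2)c(OCc2ccccc2)c1 | intermediate
10 | 8-bromo-5,7,3',4'-tetra-O-benzyl-(+)-catechin | O[C@H]1Cc2c(OCc3ccccc3)cc(OCc3ccccc3)c(Br)c2O[C@@H]1c1ccc(OCc2ccccc2)c(OCc2ccccc2)c1 | intermediate
11 | lower-unit C4 cation of 7 (galloyl-bridged on the α face) as ion pair with the DDQ-derived hydroquinone monoanion | O=C(O[C@@H]1[C@@H](c2c(OCc4ccccc4)cc(OCc4ccccc4)c3c2O[C@H](c2ccc(OCc4ccccc4)c(OCc4ccccc4)c2)[C@H](OC(=O)c2cc(OCc4ccccc4)c(OCc4ccccc4)c(OCc4ccccc4)c2)[CH+]3)c2c(OCc3ccccc3)cc(OCc3ccccc3)c(Br)c2O[C@@H]1c1ccc(OCc2ccccc2)c(OCc2ccccc2)c1)c1cc(OCc2ccccc2)c(OCc2ccccc2)c(OCc2ccccc2)c1.[O-]c1c(Cl)c(Cl)c(O)c(C#N)c1C#N | intermediate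
12 | 8-bromo-hepta-O-benzyl-ECG-(4β→8)-hepta-O-benzyl-ECG-(4β→6)-8-bromo-tetra-O-benzyl-catechin | O=C(O[C@@H]1[C@@H](c2c(OCc4ccccc4)cc(OCc4ccccc4)c3c2O[C@H](c2ccc(OCc4ccccc4)c(OCc4ccccc4)c2)[C@H](OC(=O)c2cc(OCc4ccccc4)c(OCc4ccccc4)c(OCc4ccccc4)c2)[C@H]3c2c(OCc4ccccc4)c(Br)c3c(c2OCc4ccccc4)C[C@H](O)[C@@H](c2ccc(OCc4ccccc4)c(OCc4ccccc4)c2)O3)c2c(OCc3ccccc3)cc(OCc3ccccc3)c(Br)c2O[C@@H]1c1ccc(OCc2ccccc2)c(OCc2ccccc2)c1)c1cc(OCc2ccccc2)c(OCc2ccccc2)c(OCc2ccccc2)c1 | intermediate
13 | CNP0154615.1, ECG-(4β→8)-ECG-(4β→6)-catechin (top 2R,3R,4R; middle 2R,3R,4S; bottom 2R,3S) | O=C(O[C@@H]1[C@@H](c2c(O)cc(O)c3c2O[C@H](c2ccc(O)c(O)c2)[C@H](OC(=O)c2cc(O)c(O)c(O)c2)[C@H]3c2c(O)cc3c(c2O)C[C@H](O)[C@@H](c2ccc(O)c(O)c2)O3)c2c(O)cc(O)cc2O[C@@H]1c1ccc(O)c(O)c1)c1cc(O)c(O)c(O)c1 | target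

**Step count and risk**

Total steps: 8. Longest linear sequence: 6 (steps 1, 2, 3, 4, 7, 8).

Most likely to fail, first: step 7. DDQ may not discriminate cleanly between the lower-unit C4 methylene and other benzylic sites of the dimer. Cation 11 must also be captured at the crowded C6 of 10 in competition with the free C6 of the dimer itself. The fallback is orthogonal activation, so the dimer never has to be oxidised. It sets out from 4. DDQ and 2-ethoxyethanol in CH2Cl2 give the isolable hepta-O-benzyl-ECG 4β-(2-ethoxyethyl) ether F1. Exchange with 2,6-dimethylbenzenethiol (Cc1cccc(C)c1S) under BF3·OEt2 at −78 °C gives the 4β-(2,6-dimethylphenylsulfanyl) derivative F2, whose C–S bond is inert to hard Lewis acids. F2 then replaces 4 as the C8 nucleophile toward cation 6, made from 5 as in step 4, giving the dimer 4β-thioether F3. The soft thiophile AgOTf (silver trifluoromethanesulfonate) in CH2Cl2 at −40 °C ionises F3 in the presence of excess 10, and C6 attack gives 12, where the fallback comes back to the route.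

Second: step 4. Without an alcohol trap, cation 6 may collapse to the flav-3-ene or be hydrolysed before 4 is added. The fallback uses a classical isolable leaving group. It sets out from 5: DDQ with 2-ethoxyethanol in CH2Cl2 gives the 8-bromo-hepta-O-benzyl-ECG 4β-(2-ethoxyethyl) ether F4, which is purified and condensed with 4 under catalytic TMSOTf in CH2Cl2 at −78 °C to give 7, where it comes back to the route.

Third: step 8. Twenty reductive cleavages are needed on one large substrate, bromide can slow the catalyst, and the free polyphenol is sensitive to air and acid. The fallback removes the halogens by a radical chain before any palladium is used. It sets out from 12: n-Bu3SnH and AIBN in toluene at 90 °C give the bromine-free octadeca-O-benzyl trimer F5, and hydrogenolysis of F5 over Pd(OH)2/C in THF/MeOH/H2O then gives 13.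

**Further compounds**

F1 | step 7 | hepta-O-benzyl-ECG 4β-(2-ethoxyethyl) ether | O=C(O[C@@H]1[C@@H](OCCOCC)c2c(OCc3ccccc3)cc(OCc3ccccc3)cc2O[C@@H]1c1ccc(OCc2ccccc2)c(OCc2ccccc2)c1)c1cc(OCc2ccccc2)c(OCc2ccccc2)c(OCc2ccccc2)c1
F2 | step 7 | 4β-(2,6-dimethylphenylsulfanyl)-hepta-O-benzyl-ECG | O=C(O[C@@H]1[C@@H](Sc3c(C)cccc3C)c2c(OCc3ccccc3)cc(OCc3ccccc3)cc2O[C@@H]1c1ccc(OCc2ccccc2)c(OCc2ccccc2)c1)c1cc(OCc2ccccc2)c(OCc2ccccc2)c(OCc2ccccc2)c1
F3 | step 7 | 8-bromo-hepta-O-benzyl-ECG-(4β→8)-[4β-(2,6-dimethylphenylsulfanyl)-hepta-O-benzyl-ECG] | O=C(O[C@@H]1[C@@H](c2c(OCc4ccccc4)cc(OCc4ccccc4)c3c2O[C@H](c2ccc(OCc4ccccc4)c(OCc4ccccc4)c2)[C@H](OC(=O)c2cc(OCc4ccccc4)c(OCc4ccccc4)c(OCc4ccccc4)c2)[C@H]3Sc2c(C)cccc2C)c2c(OCc3ccccc3)cc(OCc3ccccc3)c(Br)c2O[C@@H]1c1ccc(OCc2ccccc2)c(OCc2ccccc2)c1)c1cc(OCc2ccccc2)c(OCc2ccccc2)c(OCc2ccccc2)c1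
F4 | step 4 | 8-bromo-hepta-O-benzyl-ECG 4β-(2-ethoxyethyl) ether | O=C(O[C@@H]1[C@@H](OCCOCC)c2c(OCc3ccccc3)cc(OCc3ccccc3)c(Br)c2O[C@@H]1c1ccc(OCc2ccccc2)c(OCc2ccccc2)c1)c1cc(OCc2ccccc2)c(OCc2ccccc2)c(OCc2ccccc2)c1
F5 | step 8 | octadeca-O-benzyl ECG-(4β→8)-ECG-(4β→6)-catechin (bromine-free) | O=C(O[C@@H]1[C@@H](c2c(OCc4ccccc4)cc(OCc4ccccc4)c3c2O[C@H](c2ccc(OCc4ccccc4)c(OCc4ccccc4)c2)[C@H](OC(=O)c2cc(OCc4ccccc4)c(OCc4ccccc4)c(OCc4ccccc4)c2)[C@H]3c2c(OCc4ccccc4)cc3c(c2OCc4ccccc4)C[C@H](O)[C@@H](c2ccc(OCc4ccccc4)c(OCc4ccccc4)c2)O3)c2c(OCc3ccccc3)cc(OCc3ccccc3)cc2O[C@@H]1c1ccc(OCc2ccccc2)c(OCc2ccccc2)c1)c1cc(OCc2ccccc2)c(OCc2ccccc2)c(OCc2ccccc2)c1
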